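The 2,5-dihydrofuran ring (O1, C2, C3, C3a, C7a of the hexahydrobenzofuran) is disconnected into an allylic sulfonium salt and (Z)-3-iodo-2-methylacrolein. In one flask a chiral sulfonium ylide adds to the aldehyde to give a trans-vinyl oxirane (C3–C2 bond), and a copper-catalysed ring expansion then moves the oxirane oxygen from C3 to C7a (O1–C7a bond). The step exploits C7a as the tertiary terminus of the allyl unit C3–C3a=C7a of the cyclohexene ring. The precursor is a spiro-ketal cyclohexenylmethyl sulfonium triflate. The sulfide sets C2, the oxygen shift relays it to C7a, ketone reduction then sets C6, and a Suzuki coupling adds the pentaene.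

Key step: step 7

Remark: the side-chain alkene next to the ring is Z (C2 of the ring and the chain on the same side) and all others are E, as drawn in the target; the (1S,4S,5S) sulfide is assumed to give the (2S,3S)-oxirane 11, and its enantiomer would be used if the sense of induction is the opposite.

**Step 1**
Reactants: 1 ethyl 2,6,6-trimethyl-4-oxocyclohex-2-ene-1-carboxylate (racemic)
Product: 2 ethyl 7,9,9-trimethyl-1,4-dioxaspiro[4.5]dec-7-ene-8-carboxylate
Conditions: ethylene glycol, p-TsOH (cat.), toluene, reflux, Dean–Stark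
Reagents that add atoms: ethylene glycol, OCCO
Why: Acid-catalysed ketalisation of the enone runs through the dienol and moves the double bond to the β,γ-position, here into conjugation with the ester, which should give the tetrasubstituted alkene (future C3a=C7a) and leaves no stereocentre.

**Step 2**
Reactants: 2 ethyl 7,9,9-trimethyl-1,4-dioxaspiro[4.5]dec-7-ene-8-carboxylate
Product: 3 (7,9,9-trimethyl-1,4-dioxaspiro[4.5]dec-7-en-8-yl)methanol
Conditions: LiAlH4, Et2O, 0 °C to rt
Reagents that add atoms: none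
Why: Hydride reduction of the hindered conjugated ester should give the primary allylic alcohol while the ketal is inert.

**Step 3**
Reactants: 3 (7,9,9-trimethyl-1,4-dioxaspiro[4.5]dec-7-en-8-yl)methanol
Product: 4 8-(bromomethyl)-7,9,9-trimethyl-1,4-dioxaspiro[4.5]dec-7-ene
Conditions: CBr4, PPh3, CH2Cl2, 0 °C; used at once
Reagents that add atoms: carbon tetrabromide, BrC(Br)(Br)Br
Why: The Appel reaction converts the allylic alcohol into the bromide under neutral conditions that the ketal should tolerate.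

**Step 4**
Reactants: 4 8-(bromomethyl)-7,9,9-trimethyl-1,4-dioxaspiro[4.5]dec-7-ene
Product: 5 (1S,4S,5S)-4,7,7-trimethyl-6-[(7,9,9-trimethyl-1,4-dioxaspiro[4.5]dec-7-en-8-yl)methyl]-6-thiabicyclo[3.2.1]octan-6-ium trifluoromethanesulfonate (one sulfur epimer, configuration at sulfur not specified)
Conditions: (1S,4S,5S)-isothiocineole, LiOSO2CF3, CH2Cl2/H2O, rt
Reagents that add atoms: (1S,4S,5S)-4,7,7-trimethyl-6-thiabicyclo[3.2.1]octane (isothiocineole), C[C@H]1CC[C@H]2C[C@@H]1SC2(C)C; lithium trifluoromethanesulfonate, [Li+].[O-]S(=O)(=O)C(F)(F)F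
Why: S-Alkylation of the thioether by the reactive allylic bromide with triflate metathesis should give the sulfonium salt, the bicyclic sulfide being alkylated on its less hindered lone pair.

**Step 5**
Reactants: 6 prop-2-yn-1-ol
Product: 8 (2Z)-3-iodo-2-methylprop-2-en-1-ol, via alkenylmagnesium alkoxide 7 (not isolated)
Conditions: MeMgBr (2.5 equiv), CuI (cat.), Et2O, −10 °C to rt; then iodine, −78 °C to rt
Reagents that add atoms: methylmagnesium bromide, C[Mg]Br; iodine, [I][I]
Why: Copper-catalysed anti-carbomagnesiation of the propargylic alkoxide places magnesium cis to the CH2O group through a chelate, and iodinolysis with retention should give the Z-iodide.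

**Step 6**
Reactants: 8 (2Z)-3-iodo-2-methylprop-2-en-1-ol
Product: 9 (2Z)-3-iodo-2-methylprop-2-enal
Conditions: MnO2, CH2Cl2, rt, dark; used at once
Reagents that add atoms: none
Why: Allylic oxidation with MnO2 is neutral and should keep the Z geometry of the labile enal.

**Step 7**
Reactants: 5 sulfonium triflate; 9 (2Z)-3-iodo-2-methylprop-2-enal
Product: 12 (2R,7aR)-2-[(1Z)-1-iodoprop-1-en-2-yl]-4,4,7a-trimethyl-2,4,5,7a-tetrahydro-7H-spiro[1-benzofuran-6,2'-[1,3]dioxolane], via sulfonium ylide 10 (not isolated), via trans-vinyl oxirane 11 (not isolated)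
Conditions: KN(SiMe3)2, THF, −78 °C, then 9, −78 to −20 °C; then Cu(CF3COCHCOCF3)2 (5 mol%), toluene, 60 °C
Reagents that add atoms: none
Why: Deprotonation of 5 gives the semi-stabilised allylic ylide 10, which adds through its α-carbon to the aldehyde of 9 to a betaine that closes (3-exo-tet, loss of the sulfide) to the trans-vinyl oxirane 11; the copper Lewis acid then ionises the allylic C3–O bond and the alkoxide, still held on C2, closes on the tertiary allyl terminus C7a (formally 5-endo, a 1,3-oxygen shift). The closest known reactions are the asymmetric sulfonium-ylide epoxidation of aldehydes with allylic salts of a chiral sulfide and the Cu(CF3COCHCOCF3)2-catalysed ring expansion of vinyl oxiranes to 2,5-dihydrofurans. C2 is set by the chiral sulfide (face of the ylide carbon plus reversible anti-betaine formation, hence the trans-oxirane with (2S,3S) configuration), and C7a by suprafacial transfer from the oxirane carbon C3: the oxygen leaves and re-enters on the same face of the allyl unit, so the (2S,3S)-oxirane should give the (2R,7aR)-dihydrofuran. The step needs α- over γ-attack of the ylide (the γ-carbon is fully substituted), 1,2- over conjugate addition to the enal (usual for sulfonium ylides), and cleavage of the C3–O and not the C2–O oxirane bond (only C3–O gives a cation with a tertiary terminus). The ring carries no other stereocentre at this stage, so nothing in the substrate opposes the relay.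

**Step 8**
Reactants: 12 spiro-ketal dihydrofuran
Product: 13 (2R,7aR)-2-[(1Z)-1-iodoprop-1-en-2-yl]-4,4,7a-trimethyl-4,5,7,7a-tetrahydro-1-benzofuran-6(2H)-one
Conditions: PPTS (cat.), acetone/H2O, 40 °C
Reagents that add atoms: water, O
Why: Mild acid-catalysed hydrolysis of the dioxolane should free the ketone while the allylic ether bonds, which ionise only under stronger acid, and both stereocentres stay untouched.

**Step 9**
Reactants: 13 ketone
Product: 14 (2R,6S,7aR)-2-[(1Z)-1-iodoprop-1-en-2-yl]-4,4,7a-trimethyl-2,4,5,6,7,7a-hexahydro-1-benzofuran-6-ol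
Conditions: LiBH(s-Bu)3, THF, −78 °C; H2O work-up
Reagents that add atoms: none
Why: In this substrate-controlled reduction the bulky trialkylborohydride should attack the ketone from the face opposite the two syn-axial methyl groups on C4 and C7a (equatorial attack), which gives the axial (6S) alcohol cis to the C7a methyl.

**Step 10**
Reactants: 15 (2E,4E,6E)-2,7-dimethylocta-2,4,6-trienedial
Product: 16 ethyl (2E,4E,6E,8E)-4,9-dimethyl-10-oxodeca-2,4,6,8-tetraenoate
Conditions: (EtO)2P(O)CH2CO2Et (1 equiv), NaH, THF, 0 °C, added to 15 in slight excess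
Reagents that add atoms: triethyl phosphonoacetate, CCOC(=O)CP(=O)(OCC)OCC
Why: The Horner–Wadsworth–Emmons reaction is E-selective and should stop at mono-olefination because the remaining aldehyde of 16 is more conjugated and less electrophilic than those of 15.

**Step 11**
Reactants: 16 ethyl (2E,4E,6E,8E)-4,9-dimethyl-10-oxodeca-2,4,6,8-tetraenoate
Product: 17 ethyl (2E,4E,6E,8E,10E)-4,9-dimethyl-11-(4,4,5,5-tetramethyl-1,3,2-dioxaborolan-2-yl)undeca-2,4,6,8,10-pentaenoate
Conditions: CH2(Bpin)2, lithium 2,2,6,6-tetramethylpiperidide, THF, 0 °C; then 16, −78 °C to rt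
Reagents that add atoms: 2,2'-methylenebis(4,4,5,5-tetramethyl-1,3,2-dioxaborolane), C(B1OC(C)(C)C(C)(C)O1)B1OC(C)(C)C(C)(C)O1
Why: In the boron-Wittig olefination the lithiated gem-diborylmethane adds to the aldehyde (not to the ester at low temperature) and syn B–O elimination should give the E-alkenyl boronate.

**Step 12**
Reactants: 17 boronate ester
Product: 18 (2E,4E,6E,8E,10E)-4,9-dimethyl-11-(4,4,5,5-tetramethyl-1,3,2-dioxaborolan-2-yl)undeca-2,4,6,8,10-pentaen-1-ol
Conditions: i-Bu2AlH, CH2Cl2, −78 °C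
Reagents that add atoms: none
Why: 1,2-Reduction of the conjugated ester with the aluminium hydride should give the allylic alcohol and leave the C–B bond and the alkene geometries unchanged.

**Step 13**
Reactants: 14 hydroxy vinyl iodide; 18 pentaenyl boronate
Product: 19 (2R,6S,7aR)-2-[(2Z,4E,6E,8E,10E,12E)-14-hydroxy-6,11-dimethyltetradeca-2,4,6,8,10,12-hexaen-2-yl]-4,4,7a-trimethyl-2,4,5,6,7,7a-hexahydro-1-benzofuran-6-ol
Conditions: Pd(PPh3)4 (5 mol%), K3PO4, THF/H2O, rt, argon, dark
Reagents that add atoms: none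
Why: Suzuki–Miyaura cross-coupling proceeds with retention at both partners (Z iodide, E boronate) and tolerates the two free hydroxyl groups, so it should give the target directly.

**Compound list**
1 | ethyl 2,6,6-trimethyl-4-oxocyclohex-2-ene-1-carboxylate (racemic) | CCOC(=O)C1C(C)=CC(=O)CC1(C)C | starting material
2 | ethyl 7,9,9-trimethyl-1,4-dioxaspiro[4.5]dec-7-ene-8-carboxylate | CCOC(=O)C1=C(C)CC2(CC1(C)C)OCCO2 | intermediate
3 | (7,9,9-trimethyl-1,4-dioxaspiro[4.5]dec-7-en-8-yl)methanol | OCC1=C(C)CC2(CC1(C)C)OCCO2 | intermediate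
4 | 8-(bromomethyl)-7,9,9-trimethyl-1,4-dioxaspiro[4.5]dec-7-ene | BrCC1=C(C)CC2(CC1(C)C)OCCO2 | intermediate
5 | (1S,4S,5S)-4,7,7-trimethyl-6-[(7,9,9-trimethyl-1,4-dioxaspiro[4.5]dec-7-en-8-yl)methyl]-6-thiabicyclo[3.2.1]octan-6-ium trifluoromethanesulfonate | C[C@H]1CC[C@H]2C[C@@H]1[S+](CC3=C(C)CC4(CC3(C)C)OCCO4)C2(C)C.[O-]S(=O)(=O)C(F)(F)F | intermediate
6 | prop-2-yn-1-ol | C#CCO | starting material
7 | bromomagnesium (2Z)-3-(bromomagnesio)-2-methylprop-2-en-1-olate | Br[Mg]OC/C(C)=C\[Mg]Br | intermediate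
8 | (2Z)-3-iodo-2-methylprop-2-en-1-ol | OC/C(C)=C\I | intermediate
9 | (2Z)-3-iodo-2-methylprop-2-enal | O=C/C(C)=C\I | intermediate
10 | sulfonium ylide of 5 (carbanion on the CH between sulfur and the ring) | C[C@H]1CC[C@H]2C[C@@H]1[S+]([CH-]C3=C(C)CC4(CC3(C)C)OCCO4)C2(C)C | intermediate
11 | (2S,3S)-2-[(1Z)-1-iodoprop-1-en-2-yl]-3-(7,9,9-trimethyl-1,4-dioxaspiro[4.5]dec-7-en-8-yl)oxirane | C/C(=C/I)[C@@H]1O[C@H]1C2=C(C)CC3(CC2(C)C)OCCO3 | intermediate
12 | (2R,7aR)-2-[(1Z)-1-iodoprop-1-en-2-yl]-4,4,7a-trimethyl-2,4,5,7a-tetrahydro-7H-spiro[1-benzofuran-6,2'-[1,3]dioxolane] | C/C(=C/I)[C@H]1C=C2C(C)(C)CC3(OCCO3)C[C@@]2(C)O1 | intermediate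
13 | (2R,7aR)-2-[(1Z)-1-iodoprop-1-en-2-yl]-4,4,7a-trimethyl-4,5,7,7a-tetrahydro-1-benzofuran-6(2H)-one | C/C(=C/I)[C@H]1C=C2C(C)(C)CC(=O)C[C@@]2(C)O1 | intermediate
14 | (2R,6S,7aR)-2-[(1Z)-1-iodoprop-1-en-2-yl]-4,4,7a-trimethyl-2,4,5,6,7,7a-hexahydro-1-benzofuran-6-ol | C/C(=C/I)[C@H]1C=C2C(C)(C)C[C@H](O)C[C@@]2(C)O1 | intermediate
15 | (2E,4E,6E)-2,7-dimethylocta-2,4,6-trienedial | O=C/C(C)=C/C=C/C=C(C)/C=O | starting material
16 | ethyl (2E,4E,6E,8E)-4,9-dimethyl-10-oxodeca-2,4,6,8-tetraenoate | CCOC(=O)/C=C/C(C)=C/C=C/C=C(C)/C=O | intermediate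
17 | ethyl (2E,4E,6E,8E,10E)-4,9-dimethyl-11-(4,4,5,5-tetramethyl-1,3,2-dioxaborolan-2-yl)undeca-2,4,6,8,10-pentaenoate | CCOC(=O)/C=C/C(C)=C/C=C/C=C(C)/C=C/B1OC(C)(C)C(C)(C)O1 | intermediate
18 | (2E,4E,6E,8E,10E)-4,9-dimethyl-11-(4,4,5,5-tetramethyl-1,3,2-dioxaborolan-2-yl)undeca-2,4,6,8,10-pentaen-1-ol | OC/C=C/C(C)=C/C=C/C=C(C)/C=C/B1OC(C)(C)C(C)(C)O1 | intermediate
19 | (2R,6S,7aR)-2-[(2Z,4E,6E,8E,10E,12E)-14-hydroxy-6,11-dimethyltetradeca-2,4,6,8,10,12-hexaen-2-yl]-4,4,7a-trimethyl-2,4,5,6,7,7a-hexahydro-1-benzofuran-6-ol | C/C(=C/C=C/C(C)=C/C=C/C=C(C)/C=C/CO)[C@H]1C=C2C(C)(C)C[C@H](O)C[C@@]2(C)O1 | target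

Total step count: 13. Longest linear sequence: 8 steps (steps 1, 2, 3, 4, 7, 8, 9, 13).

**Steps most likely to fail**

Step 7. The relay from the oxirane to C7a may be lost: if the oxirane ionises fully, the alkoxide can rotate and attack either face of the allyl cation, and imperfect trans-selectivity in the betaine step would add to this. The fallback replaces the kinetic relay by thermodynamic recycling. It sets out from 12 obtained as a mixture with its C7a-epimer, the (2R,7aS)-spiro ketal F1. The mixture is hydrolysed as in step 8, and ketone 13 is separated from the (2R,7aS)-ketone F2. F2 is then treated with DBU in toluene at rt, which should open it by retro-oxa-Michael elimination to the (Z)-hydroxy dienone F3. F3 recloses by 5-exo-trig oxa-Michael addition to a mixture of 13 and F2, which is separated again and recycled. The fallback comes back to the route at 13.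

Step 8. The acid may ionise the tertiary allylic C7a–O1 bond or the doubly allylic C2–O1 bond (epimerisation, ring opening), or promote β-elimination of the new β-alkoxy ketone. The fallback unmasks the ketone without aqueous acid at ketal-cleaving strength and sets out from 12. Me3SiOSO2CF3 and i-Pr2NEt in CH2Cl2 at −78 °C should open the dioxolane under basic conditions to the 2-(trimethylsilyloxy)ethyl enol ether F4 (ketal-to-enol-ether elimination). F4 is hydrolysed in pH 5 acetate buffer/THF at 0 °C, where an enol ether is cleaved but an allylic ether is not. The fallback comes back at 13.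

Step 13. The basic aqueous medium may cause protodeboronation or decay of the polyenyl boronate, slow transmetalation, or Z-to-E drift of the iodide. The fallback is a base-free Stille union and sets out from 16. A Takai-type chromium-mediated stannyl olefination (Bu3SnCHBr2, CrCl2, LiI, THF) should give the (E)-stannane ester F5. Reduction with i-Bu2AlH at −78 °C gives the stannane alcohol F6. F6 is coupled with 14 (Pd2(dba)3, AsPh3, N-methylpyrrolidone, rt, dark), and the fallback comes back at 19.

**Further compounds**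
F1 | step 7 | (2R,7aS)-2-[(1Z)-1-iodoprop-1-en-2-yl]-4,4,7a-trimethyl-2,4,5,7a-tetrahydro-7H-spiro[1-benzofuran-6,2'-[1,3]dioxolane] | C/C(=C/I)[C@H]1C=C2C(C)(C)CC3(OCCO3)C[C@]2(C)O1
F2 | step 7 | (2R,7aS)-2-[(1Z)-1-iodoprop-1-en-2-yl]-4,4,7a-trimethyl-4,5,7,7a-tetrahydro-1-benzofuran-6(2H)-one | C/C(=C/I)[C@H]1C=C2C(C)(C)CC(=O)C[C@]2(C)O1
F3 | step 7 | (4Z)-4-[(2R,3Z)-2-hydroxy-4-iodo-3-methylbut-3-en-1-ylidene]-3,5,5-trimethylcyclohex-2-en-1-one | C/C(=C/I)[C@H](O)/C=C1\C(C)=CC(=O)CC1(C)C
F4 | step 8 | (2R,7aR)-2-[(1Z)-1-iodoprop-1-en-2-yl]-4,4,7a-trimethyl-6-[2-(trimethylsilyloxy)ethoxy]-2,4,7,7a-tetrahydro-1-benzofuran | C/C(=C/I)[C@H]1C=C2C(C)(C)C=C(OCCO[Si](C)(C)C)C[C@@]2(C)O1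
F5 | step 13 | ethyl (2E,4E,6E,8E,10E)-4,9-dimethyl-11-(tributylstannyl)undeca-2,4,6,8,10-pentaenoate | CCOC(=O)/C=C/C(C)=C/C=C/C=C(C)/C=C/[Sn](CCCC)(CCCC)CCCC
F6 | step 13 | (2E,4E,6E,8E,10E)-4,9-dimethyl-11-(tributylstannyl)undeca-2,4,6,8,10-pentaen-1-ol | OC/C=C/C(C)=C/C=C/C=C(C)/C=C/[Sn](CCCC)(CCCC)CCCC
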